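Daucane numbering: C1 quaternary ring-fusion carbon, C4 isopropyl carbinol, C5 ring-fusion CH, C6 acyloxy carbon; ring A cyclopentane, ring B cycloheptane. The plan rests on the cis array O–C4–C5–C6 on ring A, read as a β-lactone. One nucleophile-catalysed aldol-lactonisation of an acyclic keto acid forges C4–C5, closes ring A, sets C4 and C5 and leaves C6 acyl-activated. The keto acid is (−)-menthone recut. Dehydrogenation, conjugate allylation (C1) and scission of the C4–C6 bond open its cyclohexane, which the key step re-stitches one atom shorter. Ring B is then added by alkoxyallylation at C6 and ring-closing metathesis (C8=C9).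

Key step: step 4

Assumption: the (R)-antipode of homobenzotetramisole is taken to induce the sense needed at C4 and C5. Both antipodes are available, so the other one would be used unchanged if the induction runs the opposite way.

Step 1
Reactants: 1 (−)-menthone
Product: 3 (S)-(+)-piperitone, via trimethylsilyl enol ether 2 (not isolated)
Conditions: LiN(i-Pr)2, Me3SiCl, THF, −78 °C; crude 2, Pd(OAc)2 (10 mol %), O2 (1 atm), DMSO, rt
Reagents that add atoms: none
Why: Kinetic deprotonation at the CH2 flank followed by Saegusa–Ito oxidation places the double bond toward the methyl-bearing carbon, erases that stereocentre on purpose and leaves the never-enolised isopropyl-bearing stereocentre as the only source of chirality.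

Step 2
Reactants: 3 (S)-(+)-piperitone
Product: 4 (3R,6S)-3-allyl-6-isopropyl-3-methylcyclohexan-1-one
Conditions: allyltrimethylsilane, TiCl4, CH2Cl2, −78 °C; then H2O
Reagents that add atoms: allyltrimethylsilane, C=CC[Si](C)(C)C
Why: The Hosomi–Sakurai conjugate allylation builds quaternary C1; axial (antiparallel) attack on the half-chair with a pseudo-equatorial isopropyl group should place the allyl group cis to it, and any C1 epimer is removed later as a diastereomer of lactone 9.

Step 3
Reactants: 4 (3R,6S)-3-allyl-6-isopropyl-3-methylcyclohexan-1-one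
Product: 6 (R)-3-allyl-3,7-dimethyl-6-oxooctanoic acid, via tertiary hydroperoxide 5 (not isolated)
Conditions: O2 (1 atm), KOt-Bu, t-BuOH–THF, 0 °C to rt; then aq. HCl
Reagents that add atoms: dioxygen, O=O
Why: Base-mediated autoxidation of the more substituted enolate gives the tertiary α-hydroperoxide, which fragments to the isopropyl ketone (C4) and the carboxylate (C6) as is known for 2-alkylcyclohexanones, while C5 is shielded by the neighbouring quaternary carbon and the allyl group is inert.

Step 4
Reactants: 6 (R)-3-allyl-3,7-dimethyl-6-oxooctanoic acid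
Product: 9 (1R,2R,5R)-2-allyl-5-isopropyl-2-methyl-6-oxabicyclo[3.2.0]heptan-7-one, via mixed carboxylic sulfonic anhydride 7 (not isolated), via acylammonium ion 8 (not isolated)
Conditions: TsCl, (R)-homobenzotetramisole (20 mol %), LiCl, i-Pr2NEt, CH2Cl2, rt, slow addition of 6
Reagents that add atoms: none
Why: TsCl converts acid 6 into anhydride 7, the isothiourea displaces tosylate to give acylammonium ion 8, and the amine base deprotonates C5 to a (Z)-ammonium enolate that adds to the lithium-activated C4 ketone, after which the tertiary alkoxide expels the catalyst from C6. The closest known reaction type is the nucleophile-catalysed aldol-lactonisation of keto acids to cyclopentane-fused β-lactones. Ring A closes by a 5-(enolexo)-exo-trig aldol addition (bond C4–C5) and the oxetanone closes 4-exo-trig (bond O–C6). The four-membered ring can only be cis-fused, which forces the C4 oxygen and C6 onto one face and the isopropyl group and H5 onto the other, while the phenyl-bearing stereocentre of the catalyst, with the enolate locked by an S···O contact, decides which enolate face attacks and so fixes C4 and C5 relative to C1, whose own bias (methyl against allyl) is too small to resist. Chemoselectivity is secured because only the carboxyl group can be activated and only C5 can become the catalyst-bound enolate, closure being helped by the gem-dialkyl effect of C1 and by slow addition that suppresses ketene dimerisation. Acid of the wrong C1 configuration carried over from step 2 ends as a diastereomeric lactone and is removed by chromatography.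

Step 5
Reactants: 9 (1R,2R,5R)-2-allyl-5-isopropyl-2-methyl-6-oxabicyclo[3.2.0]heptan-7-one
Product: 10 (1R,2S,3R)-3-allyl-2-(hydroxymethyl)-1-isopropyl-3-methylcyclopentan-1-ol
Conditions: LiAlH4, Et2O, 0 °C
Reagents that add atoms: none
Why: Hydride reduction of the strained β-lactone by acyl–oxygen cleavage gives the 1,3-diol, creates no stereocentre and leaves the terminal alkene untouched.

Step 6
Reactants: 10 (1R,2S,3R)-3-allyl-2-(hydroxymethyl)-1-isopropyl-3-methylcyclopentan-1-ol
Product: 11 (1R,2R,5R)-2-allyl-5-hydroxy-5-isopropyl-2-methylcyclopentane-1-carbaldehyde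
Conditions: TEMPO (10 mol %), PhI(OAc)2, CH2Cl2, rt
Reagents that add atoms: none
Why: The oxoammonium (TEMPO) oxidation touches only the primary alcohol, its nearly neutral medium avoids retro-aldol cleavage, and C5 already holds its more stable configuration (formyl group cis to the hydroxyl, trans to the isopropyl group).

Step 7
Reactants: 12 2-methylprop-2-en-1-ol
Product: 13 tert-butyldimethyl(2-methylallyloxy)silane
Conditions: TBSCl, imidazole, DMF, rt
Reagents that add atoms: tert-butyldimethylsilyl chloride, CC(C)(C)[Si](C)(C)Cl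
Why: This is an imidazole-promoted silylation of an unhindered primary allylic alcohol.

Step 8
Reactants: 13 tert-butyldimethyl(2-methylallyloxy)silane
Product: 15 (Z)-tributyl[3-(tert-butyldimethylsilyloxy)-2-methylallyl]stannane, via lithiated silyl ether 14 (not isolated)
Conditions: s-BuLi, THF–HMPA, −78 °C; then Bu3SnCl, −78 °C
Reagents that add atoms: tributyltin chloride, CCCC[Sn](Cl)(CCCC)CCCC
Why: α-Lithiation of the allyl silyl ether (allyloxy carbanion chemistry) gives an oxygen-chelated allyl anion that is stannylated at its γ-terminus before silyl migration sets in, the internal Li–O contact fixing the Z enol ether geometry.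

Step 9
Reactants: 11 (1R,2R,5R)-2-allyl-5-hydroxy-5-isopropyl-2-methylcyclopentane-1-carbaldehyde; 15 (Z)-tributyl[3-(tert-butyldimethylsilyloxy)-2-methylallyl]stannane
Product: 16 (1R,2S,3R)-3-allyl-2-[(1R,2R)-2-(tert-butyldimethylsilyloxy)-1-hydroxy-3-methylbut-3-en-1-yl]-1-isopropyl-3-methylcyclopentan-1-ol
Conditions: MgBr2·OEt2 (3 equiv), CH2Cl2, −25 °C to 0 °C
Reagents that add atoms: none
Why: In this Lewis acid-mediated γ-alkoxyallylstannane addition MgBr2 ties the C4 hydroxyl and the aldehyde oxygen into a six-membered Cram chelate on the β-face of ring A, the stannane attacks the exposed outer face (sets C6, oxygen α in the later ring B), and the open antiperiplanar transition state gives the syn C6/C7 relationship (sets C7).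

Step 10
Reactants: 16 (1R,2S,3R)-3-allyl-2-[(1R,2R)-2-(tert-butyldimethylsilyloxy)-1-hydroxy-3-methylbut-3-en-1-yl]-1-isopropyl-3-methylcyclopentan-1-ol
Product: 17 7β-(tert-butyldimethylsilyloxy)dauc-8-ene-4β,6α-diol (trans-fused: 1β-methyl and 5α-H)
Conditions: second-generation Hoveyda–Grubbs catalyst (5 mol %), toluene (2 mM), 80 °C
Reagents that add atoms: none
Why: Ring-closing metathesis between the allyl group on C1 and the 1,1-disubstituted alkene closes seven-membered ring B as the trisubstituted C8=C9 alkene, the trans ring fusion being already fixed by C1 and C5 so that no stereocentre is formed.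

Step 11
Reactants: 17 7β-(tert-butyldimethylsilyloxy)dauc-8-ene-4β,6α-diol
Product: 18 8α,9α-epoxy-7β-(tert-butyldimethylsilyloxy)daucane-4β,6α-diol
Conditions: VO(acac)2 (5 mol %), t-BuOOH (decane), CH2Cl2, 0 °C
Reagents that add atoms: tert-butyl hydroperoxide, CC(C)(C)OO
Why: In this vanadium-catalysed hydroxyl-directed epoxidation the homoallylic 6α-hydroxyl delivers oxygen to the α-face of C8=C9, the face also left open by the 7β-silyloxy group and the angular methyl group, which sets C8 and C9.

Step 12
Reactants: 19 4-hydroxybenzoic acid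
Product: 21 4-(tert-butyldimethylsilyloxy)benzoic acid, via bis-silylated ester 20 (not isolated)
Conditions: TBSCl (2.2 equiv), imidazole, DMF, rt; then AcOH–THF–H2O, rt
Reagents that add atoms: tert-butyldimethylsilyl chloride, CC(C)(C)[Si](C)(C)Cl
Why: Exhaustive silylation followed by selective hydrolysis of the far more labile silyl ester leaves the aryl silyl ether in place.

Step 13
Reactants: 18 8α,9α-epoxy-7β-(tert-butyldimethylsilyloxy)daucane-4β,6α-diol; 21 4-(tert-butyldimethylsilyloxy)benzoic acid
Product: 22 8α,9α-epoxy-4β-hydroxy-7β-(tert-butyldimethylsilyloxy)daucan-6α-yl 4-(tert-butyldimethylsilyloxy)benzoate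
Conditions: DCC, DMAP, CH2Cl2, rt
Reagents that add atoms: none
Why: The Steglich esterification acylates the only secondary hydroxyl (C6), the tertiary C4 hydroxyl being inert, under neutral conditions that spare the epoxide.

Step 14
Reactants: 22 8α,9α-epoxy-4β-hydroxy-7β-(tert-butyldimethylsilyloxy)daucan-6α-yl 4-(tert-butyldimethylsilyloxy)benzoate
Product: 23 target CNP0290052.1 (8α,9α-epoxy-4β,7β-dihydroxydaucan-6α-yl 4-hydroxybenzoate)
Conditions: Bu4NF, AcOH (1:1), THF, 0 °C to rt
Reagents that add atoms: none
Why: Fluoride-mediated desilylation buffered with acetic acid removes both silyl groups at once and keeps the C7 alkoxide concentration too low for Payne rearrangement or C6-to-C7 acyl migration.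

Compound list
1 | (−)-menthone, (2S,5R)-2-isopropyl-5-methylcyclohexan-1-one | O=C1C[C@H](C)CC[C@H]1C(C)C | starting material
2 | {[(3R,6S)-6-isopropyl-3-methylcyclohex-1-en-1-yl]oxy}trimethylsilane | C[Si](C)(C)OC1=C[C@H](C)CC[C@H]1C(C)C | intermediate
3 | (S)-(+)-piperitone, (6S)-6-isopropyl-3-methylcyclohex-2-en-1-one | O=C1C=C(C)CC[C@H]1C(C)C | intermediate
4 | (3R,6S)-3-allyl-6-isopropyl-3-methylcyclohexan-1-one | O=C1C[C@@](C)(CC=C)CC[C@H]1C(C)C | intermediate
5 | (5R)-5-allyl-2-hydroperoxy-2-isopropyl-5-methylcyclohexan-1-one (hydroperoxide carbon undefined) | O=C1C[C@@](C)(CC=C)CCC1(OO)C(C)C | intermediate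
6 | (R)-3-allyl-3,7-dimethyl-6-oxooctanoic acid | OC(=O)C[C@@](C)(CC=C)CCC(=O)C(C)C | intermediate
7 | mixed anhydride of 6 with p-toluenesulfonic acid | CC(C)C(=O)CC[C@](C)(CC=C)CC(=O)OS(=O)(=O)c1ccc(C)cc1 | intermediate
8 | N-acyl (R)-homobenzotetramisolium ion derived from 6 | CC(C)C(=O)CC[C@](C)(CC=C)CC(=O)[N+]1=C2Sc3ccccc3N2CC[C@@H]1c1ccccc1 | intermediate
9 | (1R,2R,5R)-2-allyl-5-isopropyl-2-methyl-6-oxabicyclo[3.2.0]heptan-7-one | O=C1O[C@@]2(C(C)C)CC[C@](C)(CC=C)[C@@H]12 | intermediate
10 | (1R,2S,3R)-3-allyl-2-(hydroxymethyl)-1-isopropyl-3-methylcyclopentan-1-ol | OC[C@@H]1[C@@](C)(CC=C)CC[C@@]1(O)C(C)C | intermediate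
11 | (1R,2R,5R)-2-allyl-5-hydroxy-5-isopropyl-2-methylcyclopentane-1-carbaldehyde | O=C[C@@H]1[C@@](C)(CC=C)CC[C@@]1(O)C(C)C | intermediate
12 | 2-methylprop-2-en-1-ol | C=C(C)CO | starting material
13 | tert-butyldimethyl(2-methylallyloxy)silane | C=C(C)CO[Si](C)(C)C(C)(C)C | intermediate
14 | 1-lithio-2-methylallyl tert-butyldimethylsilyl ether | C=C(C)C([Li])O[Si](C)(C)C(C)(C)C | intermediate
15 | (Z)-tributyl[3-(tert-butyldimethylsilyloxy)-2-methylallyl]stannane | CCCC[Sn](CCCC)(CCCC)C/C(C)=C\O[Si](C)(C)C(C)(C)C | intermediate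
16 | (1R,2S,3R)-3-allyl-2-[(1R,2R)-2-(tert-butyldimethylsilyloxy)-1-hydroxy-3-methylbut-3-en-1-yl]-1-isopropyl-3-methylcyclopentan-1-ol | C=C(C)[C@@H](O[Si](C)(C)C(C)(C)C)[C@H](O)[C@@H]1[C@@](C)(CC=C)CC[C@@]1(O)C(C)C | intermediate
17 | 7β-(tert-butyldimethylsilyloxy)dauc-8-ene-4β,6α-diol (1β-methyl, 5α-H) | CC(C)[C@]1(O)CC[C@]2(C)CC=C(C)[C@@H](O[Si](C)(C)C(C)(C)C)[C@H](O)[C@H]21 | intermediate
18 | 8α,9α-epoxy-7β-(tert-butyldimethylsilyloxy)daucane-4β,6α-diol | CC(C)[C@]1(O)CC[C@]2(C)C[C@@H]3O[C@]3(C)[C@@H](O[Si](C)(C)C(C)(C)C)[C@H](O)[C@H]21 | intermediate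
19 | 4-hydroxybenzoic acid | OC(=O)c1ccc(O)cc1 | starting material
20 | tert-butyldimethylsilyl 4-(tert-butyldimethylsilyloxy)benzoate | CC(C)(C)[Si](C)(C)OC(=O)c1ccc(O[Si](C)(C)C(C)(C)C)cc1 | intermediate
21 | 4-(tert-butyldimethylsilyloxy)benzoic acid | OC(=O)c1ccc(O[Si](C)(C)C(C)(C)C)cc1 | intermediate
22 | 8α,9α-epoxy-4β-hydroxy-7β-(tert-butyldimethylsilyloxy)daucan-6α-yl 4-(tert-butyldimethylsilyloxy)benzoate | CC(C)[C@]1(O)CC[C@]2(C)C[C@@H]3O[C@]3(C)[C@@H](O[Si](C)(C)C(C)(C)C)[C@H](OC(=O)c3ccc(O[Si](C)(C)C(C)(C)C)cc3)[C@H]21 | intermediate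
23 | CNP0290052.1, (1R,4R,5S,6R,7S,8R,9S)-8,9-epoxy-4,7-dihydroxydaucan-6-yl 4-hydroxybenzoate | CC(C)[C@]1(O)CC[C@]2(C)C[C@@H]3O[C@]3(C)[C@@H](O)[C@H](OC(=O)c3ccc(O)cc3)[C@H]21 | target

Total step count: 14. Longest linear sequence: 11 steps (1, 2, 3, 4, 5, 6, 9, 10, 11, 13, 14).

Steps most likely to fail

Step 4. The aldol addition joins a neopentyl-type enolate carbon to a hindered isopropyl ketone. It may therefore be slower than ketene dimerisation or hydrolysis of the activated acid, and catalyst control over the attacking face may be incomplete.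
- The fallback sets out from 6 and returns at 10.
- Acid 6 is coupled with thiophenol (DCC, DMAP) to give the S-phenyl thioester F1.
- Soft enolisation with MgBr2·OEt2 and i-Pr2NEt in CH2Cl2 triggers a magnesium-chelated intramolecular thioester aldol addition to the cis-β-hydroxy thioester F2. The chelate keeps the C4 oxygen and C6 on one face.
- The isomer of the wrong sense relative to C1 is separated by chromatography.
- LiAlH4 reduces the thioester to diol 10.

Step 9. The doubly neopentyl aldehyde may add the stannane sluggishly. This would allow protodestannylation, and attack may partly bypass the magnesium chelate, with poor facial selectivity at C6.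
- The fallback sets out from 11 and returns at 17. It replaces chelate control by reagent control.
- Methallyl methoxymethyl ether is lithiated (s-BuLi) and borylated with the antipode of B-methoxydiisopinocampheylborane that attacks the same aldehyde face.
- After BF3·OEt2 the borane is added to 11 through a closed chair transition state. This gives the syn adduct, methoxymethyl ether F3.
- Metathesis under the conditions of step 10 gives the bicyclic methoxymethyl ether F4.
- HCl in MeOH frees dauc-8-ene-4β,6α,7β-triol F5.
- TBSOTf with 2,6-lutidine at −78 °C silylates the less hindered allylic C7 hydroxyl to give 17.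

Step 3. Oxygenation may compete at C5, or the reaction may stall or over-oxidise under the strongly basic conditions.
- The fallback sets out from 4 and returns at 6.
- Me3SiI with hexamethyldisilazane under equilibrating conditions gives the tetrasubstituted silyl enol ether F6.
- Rubottom oxidation (m-CPBA, NaHCO3) gives the tertiary α-hydroxy ketone F7.
- H5IO6 cleaves the ketol to keto acid 6.

Further compounds
F1 | step 4 | S-phenyl (R)-3-allyl-3,7-dimethyl-6-oxooctanethioate | CC(C)C(=O)CC[C@](C)(CC=C)CC(=O)Sc1ccccc1
F2 | step 4 | S-phenyl (1R,2R,5R)-2-allyl-5-hydroxy-5-isopropyl-2-methylcyclopentane-1-carbothioate | O=C(Sc1ccccc1)[C@@H]1[C@@](C)(CC=C)CC[C@@]1(O)C(C)C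
F3 | step 9 | methoxymethyl ether analogue of 16 | C=C(C)[C@@H](OCOC)[C@H](O)[C@@H]1[C@@](C)(CC=C)CC[C@@]1(O)C(C)C
F4 | step 9 | 7β-(methoxymethoxy)dauc-8-ene-4β,6α-diol | CC(C)[C@]1(O)CC[C@]2(C)CC=C(C)[C@@H](OCOC)[C@H](O)[C@H]21
F5 | step 9 | dauc-8-ene-4β,6α,7β-triol | CC(C)[C@]1(O)CC[C@]2(C)CC=C(C)[C@@H](O)[C@H](O)[C@H]21
F6 | step 3 | {[(5R)-5-allyl-2-isopropyl-5-methylcyclohex-1-en-1-yl]oxy}trimethylsilane | C[Si](C)(C)OC1=C(C(C)C)CC[C@](C)(CC=C)C1
F7 | step 3 | (5R)-5-allyl-2-hydroxy-2-isopropyl-5-methylcyclohexan-1-one (carbinol carbon undefined) | O=C1C[C@@](C)(CC=C)CCC1(O)C(C)C
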